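**Plan** (isochromene numbering of the target: ring B = O2, C1, C3, C4, C4a, C8a; ring A = C4a, C5, C6, C7, C8, C8a)

- Retrosynthesis: the two silyl ethers and the butanoate come off first; ring A is then cut at C8–C8a and C5–C4a at once, leaving a maltol-type 4-pyranone (ring B) and a C5–C8 chain. The pyranone is cut in its side chain (CH2–CH2), the chain at C6–C7.
- Enabling feature: C4a is the carbonyl carbon and C8a the α-carbon of a 4-pyranone whose 3-O and 2-alkyl group are the C4–OMe and the C3 side chain. The chain C5–C8 offers one acyl carbon (C8), one enolisable carbon (C5) and a quaternary, non-epimerisable C7 between two carbonyls.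
- Forward: maltol is O-methylated and extended at its methyl group to ring B. (S)-Lactic acid is turned via its pivalaldehyde acetal into the C5–C8 unit (aldol, oxidation, enol silylation). A one-flask conjugate reduction / Claisen acylation / Mukaiyama aldol condensation closes ring A onto ring B.
- Helpers: a hydride at C1 (makes C8a an enolate and removes the competing Michael position; taken out by dehydrogenation); the dioxolanone ring (chirality carrier, O7 protection, activation of C8; lost as pivalaldehyde); the C5=C6 silyl enol ether (masks the ketone and the acidic CH2; consumed in the key step).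
- End game: dehydrogenation at C1–C8a, butanoylation of the tertiary alcohol, removal of both silyl groups.
- Stereochemistry: C7 (S) is the only stereocentre. It comes from (S)-lactic acid by self-regeneration of the stereocentre (the electrophile enters trans to the tert-butyl group of the acetal) and is quaternary from then on.

Key step: step 7

Remark: the 5-hydroxy-6,8-dione drawn for the target is taken as the stable tautomer of the desilylated product, and the annulation product of the key step is treated as one compound although it is a pair of C8a epimers in equilibrium with its enol.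

**Route**

Step 1
Reactants: 1 maltol (3-hydroxy-2-methyl-4H-pyran-4-one)
Product: 2 3-methoxy-2-methyl-4H-pyran-4-one
Conditions: MeI, K2CO3, acetone, reflux
Reagents that add atoms: iodomethane, CI
Why: Williamson ether synthesis, in which the acidic enolic 3-OH is deprotonated by K2CO3 and methylated by SN2 on iodomethane, no stereocentre being involved.

Step 2
Reactants: 2 3-methoxy-2-methyl-4H-pyran-4-one; 3 tert-butyl(2-iodoethoxy)dimethylsilane
Product: 5 2-[3-(tert-butyldimethylsilyloxy)propyl]-3-methoxy-4H-pyran-4-one, via lithium dienolate 4 (not isolated)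
Conditions: LiN(SiMe3)2, THF, −78 °C; then 3, DMPU, −78 → 0 °C
Reagents that add atoms: none
Why: vinylogous (lateral) deprotonation of the 2-methyl group gives the cross-conjugated dienolate 4, which should be alkylated at the exocyclic carbon by the primary iodide (SN2 enolate alkylation, the same anion that is used in aldol chain extensions of maltol ethers), no stereocentre being involved.

Step 3
Reactants: 6 (S)-lactic acid; 7 pivalaldehyde
Product: 8 (2S,5S)-2-tert-butyl-5-methyl-1,3-dioxolan-4-one
Conditions: p-toluenesulfonic acid monohydrate (cat.), H2SO4 (cat.), pentane, reflux, Dean–Stark trap; crystallisation from pentane/Et2O, −78 °C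
Reagents that add atoms: none
Why: acid-catalysed acetalisation with azeotropic removal of water, in which the lactate centre is not touched and the acetal centre is set under thermodynamic control in favour of the cis isomer, which is purified by low-temperature crystallisation.

Step 4
Reactants: 8 (2S,5S)-2-tert-butyl-5-methyl-1,3-dioxolan-4-one; 9 (tert-butyldimethylsilyloxy)acetaldehyde
Product: 11 (2S,5R)-2-tert-butyl-5-[2-(tert-butyldimethylsilyloxy)-1-hydroxyethyl]-5-methyl-1,3-dioxolan-4-one (carbinol epimers), via lithium enolate 10 (not isolated)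
Conditions: LiN(i-Pr)2, THF, −78 °C; then 9, −78 °C; AcOH
Reagents that add atoms: none
Why: aldol addition of the dioxolanone enolate 10 (self-regeneration of the stereocentre), in which the tert-butyl group on the acetal carbon shields one face so that the new C–C bond forms trans to it and the aldehyde carbon takes the place of the lactate hydrogen, which fixes the future C7, while the carbinol centre is uncontrolled and is removed in step 5.

Step 5
Reactants: 11 (2S,5R)-2-tert-butyl-5-[2-(tert-butyldimethylsilyloxy)-1-hydroxyethyl]-5-methyl-1,3-dioxolan-4-one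
Product: 12 (2S,5R)-2-tert-butyl-5-[(tert-butyldimethylsilyloxy)acetyl]-5-methyl-1,3-dioxolan-4-one
Conditions: Dess–Martin periodinane, CH2Cl2, 23 °C
Reagents that add atoms: none
Why: Dess–Martin oxidation of the secondary alcohol to the ketone under conditions that should spare the acetal and the silyl ether, the quaternary centre having no hydrogen to lose.

Step 6
Reactants: 12 (2S,5R)-2-tert-butyl-5-[(tert-butyldimethylsilyloxy)acetyl]-5-methyl-1,3-dioxolan-4-one
Product: 13 (2S,5R)-2-tert-butyl-5-[2-(tert-butyldimethylsilyloxy)-1-(triethylsilyloxy)ethenyl]-5-methyl-1,3-dioxolan-4-one (alkene geometry not defined and without consequence)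
Conditions: Et3SiOTf, Et3N, CH2Cl2, 0 °C
Reagents that add atoms: triethylsilyl trifluoromethanesulfonate, CC[Si](CC)(CC)OS(=O)(=O)C(F)(F)F
Why: soft enolisation and O-silylation (silyl enol ether formation), regiodefined because the ketone can enolise only toward the CH2OSi carbon, the other α-carbon being quaternary.

Step 7
Reactants: 5 2-[3-(tert-butyldimethylsilyloxy)propyl]-3-methoxy-4H-pyran-4-one; 13 (2S,5R)-2-tert-butyl-5-[2-(tert-butyldimethylsilyloxy)-1-(triethylsilyloxy)ethenyl]-5-methyl-1,3-dioxolan-4-one
Product: 16 (7S)-5-(tert-butyldimethylsilyloxy)-3-[3-(tert-butyldimethylsilyloxy)propyl]-7-hydroxy-4-methoxy-7-methyl-1,8a-dihydro-6H-isochromene-6,8(7H)-dione (C8a epimers), via lithium enolate 14 (not isolated), via lithium diketonate 15 (not isolated)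
Conditions: LiBH(s-Bu)3, THF, −78 °C; then 13, −78 → −20 °C; then CF3CO2H, CH2Cl2, −78 → 0 °C
Reagents that add atoms: none
Why: Proposed new method: the hydride adds 1,4 to the unsubstituted C1=C8a bond of 5 and so gives the lithium enolate 14 regiospecifically; C8a of 14 attacks the acetal-ester carbonyl C8 of 13 (Claisen acylation, the ring opens and loses pivalaldehyde, the tertiary alkoxide takes the acidic C8a–H to give 15), and after acidification the silyl enol ether carbon C5 adds to the protonated vinylogous-ester carbonyl C4a and the adduct loses triethylsilanol to give C4a=C5, so that the C8–C8a and the C5–C4a bond form in one flask. The closest known reaction types are the acylation of enolates from LiBH(s-Bu)3 conjugate reduction, the C-acylation of lithium enolates by 1,3-dioxolan-4-ones (tetronic acid syntheses) and the intramolecular Mukaiyama aldol condensation; what is new is their union into a [4+2] annulation on a 4-pyranone. Ring A closes in the aldol stage by a 6-(enolendo)-exo-trig attack of C5 on C4a. No stereocentre of the target is formed: C7 comes from 13 and has no α-hydrogen, so it cannot epimerise, and the new C8a centre is formed without control and is erased in step 8. The step needs C5 to bond to C4a and not to C1, which the temporary hydride secures because C1 is sp3 and no Michael acceptor at that stage, while attack of C5 on C8 or C3 would close a four- or an eight-membered ring. It also needs C-acylation of 14 to outrun proton transfer and aldol addition, which the silyl enol ether secures by masking both the C6 ketone and the acidic C5–H of the C4 unit.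

Step 8
Reactants: 16 (7S)-5-(tert-butyldimethylsilyloxy)-3-[3-(tert-butyldimethylsilyloxy)propyl]-7-hydroxy-4-methoxy-7-methyl-1,8a-dihydro-6H-isochromene-6,8(7H)-dione
Product: 17 (7S)-5-(tert-butyldimethylsilyloxy)-3-[3-(tert-butyldimethylsilyloxy)propyl]-7-hydroxy-4-methoxy-7-methyl-6H-isochromene-6,8(7H)-dione
Conditions: 2,3-dichloro-5,6-dicyano-1,4-benzoquinone (DDQ), 1,4-dioxane, 23 → 60 °C
Reagents that add atoms: none
Why: DDQ dehydrogenation of the type that turns chroman-4-ones into chromones, in which hydride abstraction from C1 next to the ring oxygen and loss of the acidic C8a–H should give the C1=C8a vinylogous ester, removing the temporary hydrogen and the uncontrolled C8a centre while C7 is untouched.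

Step 9
Reactants: 17 (7S)-5-(tert-butyldimethylsilyloxy)-3-[3-(tert-butyldimethylsilyloxy)propyl]-7-hydroxy-4-methoxy-7-methyl-6H-isochromene-6,8(7H)-dione
Product: 18 (7S)-5-(tert-butyldimethylsilyloxy)-3-[3-(tert-butyldimethylsilyloxy)propyl]-4-methoxy-7-methyl-6,8-dioxo-7,8-dihydro-6H-isochromen-7-yl butanoate
Conditions: (n-PrCO)2O, 4-(dimethylamino)pyridine (cat.), Et3N, CH2Cl2, 0 → 23 °C
Reagents that add atoms: butanoic anhydride, CCCC(=O)OC(=O)CCC
Why: nucleophile-catalysed acyl transfer to the only free hydroxyl group (the tertiary α-ketol, as in the acetylation of tertiary azaphilone alcohols), the other two oxygens being silylated and no bond at C7 being broken, so that its configuration is kept.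

Step 10
Reactants: 18 (7S)-5-(tert-butyldimethylsilyloxy)-3-[3-(tert-butyldimethylsilyloxy)propyl]-4-methoxy-7-methyl-6,8-dioxo-7,8-dihydro-6H-isochromen-7-yl butanoate
Product: 19 (7S)-5-hydroxy-3-(3-hydroxypropyl)-4-methoxy-7-methyl-6,8-dioxo-7,8-dihydro-6H-isochromen-7-yl butanoate
Conditions: HF·pyridine, THF, 0 → 23 °C
Reagents that add atoms: none
Why: fluoride-driven cleavage of the primary and of the enol silyl ether (Si–F bond formation) under mildly acidic, non-nucleophilic conditions that should spare the tertiary butanoate and the vinylogous ester, the freed C5 enol being the diosphenol of the target.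

**Compound list**

1 | maltol (3-hydroxy-2-methyl-4H-pyran-4-one) | CC1=C(O)C(=O)C=CO1 | starting material
2 | 3-methoxy-2-methyl-4H-pyran-4-one | CC1=C(OC)C(=O)C=CO1 | intermediate
3 | tert-butyl(2-iodoethoxy)dimethylsilane | CC(C)(C)[Si](C)(C)OCCI | starting material
4 | lithium dienolate of 2 (lithium 3-methoxy-2-methylidene-2H-pyran-4-olate; not isolated) | [Li]OC1=C(OC)C(=C)OC=C1 | intermediate
5 | 2-[3-(tert-butyldimethylsilyloxy)propyl]-3-methoxy-4H-pyran-4-one | COC1=C(CCCO[Si](C)(C)C(C)(C)C)OC=CC1=O | intermediate
6 | (S)-lactic acid | C[C@H](O)C(=O)O | starting material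
7 | pivalaldehyde | CC(C)(C)C=O | starting material
8 | (2S,5S)-2-tert-butyl-5-methyl-1,3-dioxolan-4-one (cis) | C[C@@H]1O[C@H](C(C)(C)C)OC1=O | intermediate
9 | (tert-butyldimethylsilyloxy)acetaldehyde | CC(C)(C)[Si](C)(C)OCC=O | starting material
10 | lithium enolate of 8 (acetal centre as in 8; not isolated) | CC1=C(O[Li])O[C@@H](C(C)(C)C)O1 | intermediate
11 | (2S,5R)-2-tert-butyl-5-[2-(tert-butyldimethylsilyloxy)-1-hydroxyethyl]-5-methyl-1,3-dioxolan-4-one (carbinol epimers; new chain trans to tert-butyl) | C[C@]1(C(O)CO[Si](C)(C)C(C)(C)C)O[C@H](C(C)(C)C)OC1=O | intermediate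
12 | (2S,5R)-2-tert-butyl-5-[(tert-butyldimethylsilyloxy)acetyl]-5-methyl-1,3-dioxolan-4-one | C[C@]1(C(=O)CO[Si](C)(C)C(C)(C)C)O[C@H](C(C)(C)C)OC1=O | intermediate
13 | (2S,5R)-2-tert-butyl-5-[2-(tert-butyldimethylsilyloxy)-1-(triethylsilyloxy)ethenyl]-5-methyl-1,3-dioxolan-4-one (alkene geometry not defined) | C[C@]1(C(O[Si](CC)(CC)CC)=CO[Si](C)(C)C(C)(C)C)O[C@H](C(C)(C)C)OC1=O | intermediate
14 | lithium enolate of 6-[3-(tert-butyldimethylsilyloxy)propyl]-5-methoxy-2,3-dihydro-4H-pyran-4-one (not isolated) | [Li]OC1=CCOC(CCCO[Si](C)(C)C(C)(C)C)=C1OC | intermediate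
15 | lithium diketonate of the 3-acyl-2,3-dihydropyranone with free tertiary alcohol and intact silyl enol ether (carbinol configuration as in 13; not isolated) | COC1=C(CCCO[Si](C)(C)C(C)(C)C)OCC(C1=O)=C(O[Li])[C@](C)(O)C(O[Si](CC)(CC)CC)=CO[Si](C)(C)C(C)(C)C | intermediate
16 | (7S)-5-(tert-butyldimethylsilyloxy)-3-[3-(tert-butyldimethylsilyloxy)propyl]-7-hydroxy-4-methoxy-7-methyl-1,8a-dihydro-6H-isochromene-6,8(7H)-dione (C8a epimers) | O[C@@]1(C)C(=O)C2COC(CCCO[Si](C)(C)C(C)(C)C)=C(OC)C2=C(O[Si](C)(C)C(C)(C)C)C1=O | intermediate
17 | (7S)-5-(tert-butyldimethylsilyloxy)-3-[3-(tert-butyldimethylsilyloxy)propyl]-7-hydroxy-4-methoxy-7-methyl-6H-isochromene-6,8(7H)-dione | O[C@@]1(C)C(=O)C2=COC(CCCO[Si](C)(C)C(C)(C)C)=C(OC)C2=C(O[Si](C)(C)C(C)(C)C)C1=O | intermediate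
18 | (7S)-5-(tert-butyldimethylsilyloxy)-3-[3-(tert-butyldimethylsilyloxy)propyl]-4-methoxy-7-methyl-6,8-dioxo-7,8-dihydro-6H-isochromen-7-yl butanoate | CCCC(=O)O[C@@]1(C)C(=O)C2=COC(CCCO[Si](C)(C)C(C)(C)C)=C(OC)C2=C(O[Si](C)(C)C(C)(C)C)C1=O | intermediate
19 | (7S)-5-hydroxy-3-(3-hydroxypropyl)-4-methoxy-7-methyl-6,8-dioxo-7,8-dihydro-6H-isochromen-7-yl butanoate | CCCC(=O)O[C@@]1(C)C(=O)C2=COC(CCCO)=C(OC)C2=C(O)C1=O | target

**Count and risks**

Total step count: 10. Longest linear sequence: 8 steps (steps 3 to 10, from (S)-lactic acid); the pyranone branch (steps 1 and 2) joins at step 7.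

Step 7 (proposed new method). Proton transfer or silyl transfer from the C4 unit to enolate 14 may outrun C-acylation at the hindered acetal-ester carbonyl, and the acid stage may cleave silyl ethers or desilylate the enol ether before ring A closes. The fallback gives up the one-flask cascade for three separate, known reactions with isolated intermediates; it sets out from 5 and 13 and comes back at 16. Pyranone 5 is reduced with LiBH(s-Bu)3 in THF at −78 °C and the enolate is protonated with aqueous NH4Cl to give the isolated 6-[3-(tert-butyldimethylsilyloxy)propyl]-5-methoxy-2,3-dihydro-4H-pyran-4-one F1. Kinetic deprotonation of F1 at the α′-CH2 with LiN(i-Pr)2 (THF, −78 °C), crossed Claisen acylation with 13 and an AcOH quench give the isolated β-diketone 3-[(2R)-4-(tert-butyldimethylsilyloxy)-2-hydroxy-2-methyl-3-(triethylsilyloxy)but-3-enoyl]-6-[3-(tert-butyldimethylsilyloxy)propyl]-5-methoxy-2,3-dihydro-4H-pyran-4-one F2 (carbinol configuration as in 13). A separate Lewis-acid Mukaiyama aldol condensation (TiCl4, CH2Cl2, −78 °C) then closes ring A to 16.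

Step 8. Hydride abstraction may take place at the side-chain CH2 next to C3 instead of at C1, or the electron-rich dienol ether may be over-oxidised. The fallback replaces hydride abstraction by selenoxide elimination; it sets out from 16 and comes back at 17. Selenenylation of the acidic C8a position (PhSeCl, pyridine, CH2Cl2, 0 °C) gives the selenide (7R)-5-(tert-butyldimethylsilyloxy)-3-[3-(tert-butyldimethylsilyloxy)propyl]-7-hydroxy-4-methoxy-7-methyl-8a-(phenylselanyl)-1,8a-dihydro-6H-isochromene-6,8(7H)-dione F3. Oxidation with H2O2 at 0 °C and syn elimination of the selenoxide, which can only take a hydrogen from C1, give 17.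

Step 2. SN2 attack of the dienolate on the β-silyloxyethyl iodide may be slow, so that loss of HI from the iodide or self-condensation of the dienolate takes over. The fallback replaces the alkyl halide by an epoxide; it sets out from 2 and comes back at 5. Dienolate 4 (LiN(SiMe3)2, THF, −78 °C) is opened onto oxirane in the presence of BF3·OEt2 to give 2-(3-hydroxypropyl)-3-methoxy-4H-pyran-4-one F4, which is silylated (TBSCl, imidazole, DMF, 23 °C) to 5.

**Further compounds**

F1 | step 7 | 6-[3-(tert-butyldimethylsilyloxy)propyl]-5-methoxy-2,3-dihydro-4H-pyran-4-one | COC1=C(CCCO[Si](C)(C)C(C)(C)C)OCCC1=O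
F2 | step 7 | 3-[(2R)-4-(tert-butyldimethylsilyloxy)-2-hydroxy-2-methyl-3-(triethylsilyloxy)but-3-enoyl]-6-[3-(tert-butyldimethylsilyloxy)propyl]-5-methoxy-2,3-dihydro-4H-pyran-4-one | COC1=C(CCCO[Si](C)(C)C(C)(C)C)OCC(C1=O)C(=O)[C@](C)(O)C(O[Si](CC)(CC)CC)=CO[Si](C)(C)C(C)(C)C
F3 | step 8 | (7R)-5-(tert-butyldimethylsilyloxy)-3-[3-(tert-butyldimethylsilyloxy)propyl]-7-hydroxy-4-methoxy-7-methyl-8a-(phenylselanyl)-1,8a-dihydro-6H-isochromene-6,8(7H)-dione | O[C@@]1(C)C(=O)C2([Se]c3ccccc3)COC(CCCO[Si](C)(C)C(C)(C)C)=C(OC)C2=C(O[Si](C)(C)C(C)(C)C)C1=O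
F4 | step 2 | 2-(3-hydroxypropyl)-3-methoxy-4H-pyran-4-one | COC1=C(CCCO)OC=CC1=O
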